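## Structural features

Isobutyryl alkannin is a naphthazarin bicycle (5,8-dihydroxy-1,4-naphthoquinone; ring A = C1–C4/C4a/C8a, ring B = C4a/C5–C8/C8a) with a six-carbon side chain on C2. The side chain holds the only stereocentre, C1' (S), as an isobutyrate; C2' is a methylene and C3'=C4' a trisubstituted, prenyl-type olefin. C1' has no neighbouring stereocentre, so it needs one enantioselective event. It stands on the quinone ring, allylic to C2=C3 and γ to the C4 carbonyl, so base can turn it into a quinone methide and reduction or strong acid can expel the acyloxy group. Rings A and B are fused through C4a–C8a and are functionally degenerate: proton shift within the two peri O–H···O=C pairs exchanges the quinone ring and the hydroquinone ring, so both tautomers are one compound. The fragile groups are the redox-active naphthazarin, the acid- and oxidant-sensitive olefin, the ester and the C1'–O bond. The real difficulty is the oxidation pattern rather than the skeleton: the oxygens on C1, C4, C5 and C8 must end as two carbonyls and two free peri-hydroxyls next to this side chain, and cleaving peri aryl ethers needs conditions that C1'–O and C3'=C4' do not tolerate. Ring B taken alone is a C4 unit (C5–C8) with oxygen on both ends and hydrogen on C6 and C7, which is the oxidation level of a succinic anhydride bis-enol; the key step exploits this and the tautomeric degeneracy.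

## Logic of the disconnections

**11 to 6 + 8.** In one sentence: ring B is created last, at its final oxidation level, by a Diels–Alder/bridge-opening cascade between monocyclic 6 and 8. The bonds cut are C4a–C5 and C8–C8a. Cutting here means C5–C8 arrive with both oxygens in place and with the right number of hydrogens, so no phenol of ring B is ever protected or deprotected. The gain is the step from a bicyclic, doubly peri-hydroxylated quinone to a monocyclic quinone and a symmetrical C4 diene. The forward step must add at the unsubstituted double bond of 6, must be a cycloaddition and not a conjugate addition or electron transfer, and must collapse without base or strong acid.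

**8 to 7.** Two O–Si bonds are cut. This traces the diene to a commodity C4 anhydride in one operation. The forward step must silylate both enol oxygens and deliver 8 free of water and acid.

**6 to 5.** The two quinone C=O groups are traced back to two aryl–OMe groups. An electron-rich 1,4-dimethoxybenzene is oxidised much more easily than a tetraalkoxynaphthalene, so the only ether cleavage of the route is moved to the easiest possible substrate. The forward step must leave the olefin, the ester and C1' alone.

**5 to 4.** The acyl C–O bond of the ester is cut. The ester is installed before any quinone exists, which avoids acylating next to phenols. The forward step must proceed with retention at C1' and without ionising the benzylic position.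

**4 to 3.** The C3'=C4' double bond is cut. A linear prenyl group cannot be delivered directly by allylmetal addition (γ-attack gives the branched isomer), whereas an allyl group can, and is then extended. The forward step is a cross-metathesis that must not touch C1'.

**3 to 1.** The C1'–C2' bond is cut. This sets the only stereocentre by reagent control on a simple commercial aryl aldehyde. The forward step must attack the Si face of the aldehyde.

## Other disconnections considered

**Alternative 1:** This is the first idea that comes to mind. The cut is C1'–C2' on an intact, fully O-methylated naphthalene. The forward key step is asymmetric allylation of 1,4,5,8-tetramethoxynaphthalene-2-carbaldehyde A1, followed by chain extension and acylation to ester A2. Oxidative demethylation would then lead through the 5,8-dimethoxyquinone A3. The chosen plan is preferred on structural and mechanistic grounds. Four aryl ethers must be removed after the side chain is complete. Oxidation of A2 can take place in either ring. The two peri-methoxy groups of A3 sit next to carbonyls and call for Lewis acids or strong oxidants, under which C1'–O should ionise and the olefin should suffer. A1 also needs several steps of its own, so the route is longer.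

**Alternative 2:** The cut is ring A (C1–C2, C3–C4, C1–C8a). The forward key step is a Dötz benzannulation of the carbene complex (CO)5Cr=C(OMe)Ar A4 (Ar = 2,5-dimethoxyphenyl) with the chiral alkyne (S)-6-methylhept-5-en-1-yn-3-yl isobutyrate A5. This should give naphthol A6 with the side chain ortho to the new hydroxyl, and oxidation would give A3. The stereocentre is set early and regiochemistry is secure, but the product again carries the two peri-methyl ethers of ring B. The endgame problem of Alternative 1 therefore remains. Stoichiometric chromium is needed, and the propargylic acyloxy group sits next to the metal-bound vinylcarbene, where loss of carboxylate is a plausible side path.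

**Alternative 3:** This is a skeletal rearrangement. A cyclobutenedione A7 bearing the side chain would take up a lithiated 1,4-dimethoxyarene to give the 4-aryl-4-hydroxycyclobutenone A8. Thermal 4π-opening to a vinylketene, 6π-closure onto the arene and oxidation would give A3. The symmetry of the aryl group makes the regiochemistry of addition irrelevant, which is attractive. However, A7 is harder to make than the target's single stereocentre justifies, the organolithium must spare the ester, and the sequence ends once more at A3 with ring B still methylated. The chosen plan is shorter and is the only one in which ring B is born unprotected.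

Key step: step 6

Remark on the chemistry (assumption): the two naphthazarin tautomers of the target (quinone in ring A or in ring B) interconvert rapidly by proton shift and are treated as the single compound 11, written with the SMILES given. 2,5-Dimethoxybenzaldehyde, succinic anhydride and (−)-B-methoxydiisopinocampheylborane are taken as commercial.

## Steps

Step 1
Reactants: 1 2,5-dimethoxybenzaldehyde
Product: 3 (S)-1-(2,5-dimethoxyphenyl)but-3-en-1-ol, via borinate ester 2 (not isolated)
Conditions: (−)-Ipc2BOMe, CH2=CHCH2MgBr, Et2O, 0 °C to rt; then 1, −78 °C; then 3 M aq NaOH, 30% H2O2, rt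
Reagents that add atoms: allylmagnesium bromide, C=CC[Mg]Br
Why: Brown asymmetric allylboration; the B-allyldiisopinocampheylborane from the (+)-α-pinene series transfers allyl through a closed chair transition state to the Si face of the aldehyde, which for an aryl aldehyde is the (S) carbinol. The reaction is reagent-controlled and fast at −78 °C, so the ortho-methoxy group should have little influence.

Step 2
Reactants: 3 (S)-1-(2,5-dimethoxyphenyl)but-3-en-1-ol
Product: 4 (S)-1-(2,5-dimethoxyphenyl)-4-methylpent-3-en-1-ol
Conditions: (H2IMes)(PCy3)Cl2Ru=CHPh (second-generation Grubbs catalyst, 5 mol%), 2-methyl-2-butene/CH2Cl2, 40 °C, sealed vessel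
Reagents that add atoms: 2-methyl-2-butene, CC=C(C)C
Why: Olefin cross-metathesis of a terminal olefin with an excess of 2-methyl-2-butene as isopropylidene donor, driven by loss of propene. C1' is not involved and keeps its configuration.

Step 3
Reactants: 4 (S)-1-(2,5-dimethoxyphenyl)-4-methylpent-3-en-1-ol
Product: 5 (S)-1-(2,5-dimethoxyphenyl)-4-methylpent-3-en-1-yl 2-methylpropanoate
Conditions: (i-PrCO)2O, Et3N, DMAP (cat.), CH2Cl2, 0 °C to rt
Reagents that add atoms: isobutyric anhydride, CC(C)C(=O)OC(=O)C(C)C
Why: DMAP-catalysed O-acylation; the O–acyl bond is formed, so C1' is retained. The basic medium avoids ionisation of the electron-rich benzylic position.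

Step 4
Reactants: 5 (S)-1-(2,5-dimethoxyphenyl)-4-methylpent-3-en-1-yl 2-methylpropanoate
Product: 6 (S)-1-(3,6-dioxocyclohexa-1,4-dien-1-yl)-4-methylpent-3-en-1-yl 2-methylpropanoate
Conditions: (NH4)2Ce(NO3)6 (2.5 equiv), MeCN/H2O, 0 °C, short reaction time; used at once
Reagents that add atoms: water, O
Why: Oxidative demethylation of a 1,4-dimethoxyarene by tetravalent cerium via the arene radical cation, attack of water and loss of methanol. The arene is oxidised far more easily than the trisubstituted olefin, and the ester and C1' are not touched.

Step 5
Reactants: 7 succinic anhydride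
Product: 8 2,5-bis(trimethylsilyloxy)furan
Conditions: Me3SiCl, Et3N, ZnCl2 (cat.), MeCN, rt to 40 °C; filtration and distillation under argon
Reagents that add atoms: chlorotrimethylsilane, C[Si](C)(C)Cl
Why: Double soft enolisation and O-silylation of the anhydride (silyl ketene acetal formation); the aromatic furan that results favours the second silylation.

Step 6
Reactants: 6 (S)-1-(3,6-dioxocyclohexa-1,4-dien-1-yl)-4-methylpent-3-en-1-yl 2-methylpropanoate; 8 2,5-bis(trimethylsilyloxy)furan
Product: 11 isobutyryl alkannin, via oxa-bridged cycloadduct 9 (not isolated), via ring-fused tetraone 10 (not isolated)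
Conditions: 8 (1.3 equiv), CH2Cl2, −78 °C to rt, argon, dark; then THF/0.1 M aq HCl, 0 °C
Reagents that add atoms: none
Why: Normal-electron-demand Diels–Alder reaction: the bis(silyl ketene acetal) diene 8 has a very high HOMO and the unsubstituted C5=C6 bond of quinone 6 a low LUMO, so the [4+2] addition should proceed below room temperature without catalyst. The closest known reaction type is the Diels–Alder reaction of 2,5-bis(trimethylsilyloxy)furans with quinones and other electron-poor olefins, whose adducts collapse to p-quinones or hydroquinones. Ring B is closed as a six-membered carbocycle by the concerted suprafacial cycloaddition, which forms C4a–C5 and C8–C8a (naphthalene numbering) at once; the 7-oxanorbornene bridge of 9 is only a temporary second ring. On mild acid work-up each bridgehead, a silylated ketal carbon, expels the bridging oxygen or silanol with the push of its remaining oxygen, so both bridgeheads become carbonyls, hexamethyldisiloxane is lost and the ene-dione 10 results. 10 has two doubly activated methine hydrogens at C4a and C8a and should enolise twice to the aromatic naphthazarin; because the two tautomers equilibrate, no oxidant, reductant or protecting group is involved. No new stereocentre survives: the bridgehead and ring-fusion centres of 9 and 10 are destroyed on aromatisation, so endo/exo and facial selectivity are immaterial, and C1' is untouched because the conditions are neither basic nor ionising. The selectivity needed is site selectivity for C5=C6 over C2=C3 of 6, secured by the branched substituent on C2 (steric shielding, and an angular quaternary centre would otherwise have to form), and cycloaddition over conjugate addition through C3 of the furan, favoured by the absence of Lewis acid, an apolar solvent and low temperature.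

## Compound list

1 | 2,5-dimethoxybenzaldehyde | COc1ccc(OC)c(C=O)c1 | starting material
2 | (S)-1-(2,5-dimethoxyphenyl)but-3-en-1-yl diisopinocampheylborinate (isopinocampheyl groups of the (+)-α-pinene series) | C=CC[C@H](OB([C@@H]1C[C@@H]2C[C@H]([C@H]1C)C2(C)C)[C@@H]1C[C@@H]2C[C@H]([C@H]1C)C2(C)C)c1cc(OC)ccc1OC | intermediate (not isolated)
3 | (S)-1-(2,5-dimethoxyphenyl)but-3-en-1-ol | C=CC[C@H](O)c1cc(OC)ccc1OC | intermediate
4 | (S)-1-(2,5-dimethoxyphenyl)-4-methylpent-3-en-1-ol | CC(C)=CC[C@H](O)c1cc(OC)ccc1OC | intermediate
5 | (S)-1-(2,5-dimethoxyphenyl)-4-methylpent-3-en-1-yl 2-methylpropanoate | CC(C)=CC[C@H](OC(=O)C(C)C)c1cc(OC)ccc1OC | intermediate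
6 | (S)-1-(3,6-dioxocyclohexa-1,4-dien-1-yl)-4-methylpent-3-en-1-yl 2-methylpropanoate | CC(C)=CC[C@H](OC(=O)C(C)C)C1=CC(=O)C=CC1=O | intermediate
7 | succinic anhydride | O=C1CCC(=O)O1 | starting material
8 | 2,5-bis(trimethylsilyloxy)furan | C[Si](C)(C)Oc1ccc(O[Si](C)(C)C)o1 | intermediate
9 | (1S)-1-[5,8-bis(trimethylsilyloxy)-1,4-dioxo-1,4,4a,5,8,8a-hexahydro-5,8-epoxynaphthalen-2-yl]-4-methylpent-3-en-1-yl 2-methylpropanoate (bridgehead and ring-fusion centres transient, expected as a mixture, left open) | CC(C)=CC[C@H](OC(=O)C(C)C)C1=CC(=O)C2C(C1=O)C1(O[Si](C)(C)C)C=CC2(O[Si](C)(C)C)O1 | intermediate (not isolated)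
10 | (1S)-4-methyl-1-(1,4,5,8-tetraoxo-1,4,4a,5,8,8a-hexahydronaphthalen-2-yl)pent-3-en-1-yl 2-methylpropanoate (cis ring fusion, transient, left open) | CC(C)=CC[C@H](OC(=O)C(C)C)C1=CC(=O)C2C(C1=O)C(=O)C=CC2=O | intermediate (not isolated)
11 | isobutyryl alkannin, (1S)-1-(5,8-dihydroxy-1,4-dioxo-1,4-dihydronaphthalen-2-yl)-4-methylpent-3-en-1-yl 2-methylpropanoate | CC(C)=CC[C@H](OC(=O)C(C)C)C1=CC(=O)c2c(O)ccc(O)c2C1=O | target

## Step count and least certain steps

Total step count: 6. Longest linear sequence: 5 steps (steps 1, 2, 3, 4 and 6); step 5 is a one-step side branch.

**Step 6 (key step).** The most likely failure is a change of pathway. The very electron-rich diene may transfer an electron to the quinone, or add to it in a conjugate sense through C3 of the furan. The quinone would then be reduced or arylated instead of annulated. Premature hydrolysis of the moisture-sensitive diene would have the same practical effect. The fallback sets out from 6 and returns at 11. It replaces the oxa-bridged diene by the carbocyclic, less reducing 1,4-bis(trimethylsilyloxy)cyclohexa-1,3-diene F1, made from cyclohexane-1,4-dione with Me3SiCl and Et3N. Diels–Alder reaction with 6 at the unsubstituted double bond should give the bicyclo[2.2.2]octene adduct F2. Enolisation with a trace of Et3N and oxidation with Ag2O in the same flask should give the bridged quinone F3. Heating F3 in toluene should expel ethylene by retro-Diels–Alder reaction (Alder–Rickert cleavage) to the bis(trimethylsilyl) ether of the target F4. Brief treatment with dilute aqueous HCl in THF should then give 11.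

**Step 4.** The most likely failure is competitive oxidation of the trisubstituted olefin by tetravalent cerium. A second risk is acid-induced loss of the isobutyrate through the benzylic cation, which the ortho-methoxy group stabilises, before the arene is oxidised. The fallback sets out from 3 and returns at 6. It changes the order so that the electron-rich olefin never meets the oxidant. Acylation of 3 as in step 3 should give (S)-1-(2,5-dimethoxyphenyl)but-3-en-1-yl 2-methylpropanoate F5. Oxidation with (NH4)2Ce(NO3)6 should give the allyl-substituted quinone F6, whose terminal olefin is far harder to oxidise. Cross-metathesis of F6 with 2-methyl-2-butene and the second-generation Grubbs catalyst (H2IMes)(PCy3)Cl2Ru=CHPh should then give 6, since benzoquinones are tolerated by ruthenium alkylidenes.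

**Step 1.** The most likely failure is erosion of enantioselectivity. Residual allylmagnesium bromide may add without the chiral boron, or magnesium salts held by the ortho-methoxy group may open a non-chair pathway. Separation from isopinocampheol may also be tedious. The fallback sets out from 4 of insufficient enantiomeric purity and returns at 4. Oxidation with Dess–Martin periodinane should give 1-(2,5-dimethoxyphenyl)-4-methylpent-3-en-1-one F7. Reduction with (−)-Ipc2BCl in THF at −25 °C, with the aryl group as the large substituent, should return the (S) alcohol 4. The stereocentre is then set by ketone reduction and not by allyl transfer.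

**Step 2.** The most likely failure is stalling of the metathesis through chelation of the ruthenium alkylidene by the homoallylic hydroxyl and the ortho-methoxy group. Migration of the double bond by ruthenium hydride species is a second risk. The fallback sets out from 3 and returns at 4 and builds the olefin by carbonyl olefination. Silylation (t-BuMe2SiCl, imidazole) should give the silyl ether F8. Lemieux–Johnson cleavage (OsO4 cat., NaIO4) should give the aldehyde F9. Wittig reaction with the ylide from isopropyltriphenylphosphonium iodide and n-BuLi at −78 °C should give the silyl ether of 4 F10. Bu4NF in THF should then release 4.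

## Further compounds

F1 | step 6 | 1,4-bis(trimethylsilyloxy)cyclohexa-1,3-diene | C[Si](C)(C)OC1=CC=C(O[Si](C)(C)C)CC1
F2 | step 6 | (1S)-1-[5,8-bis(trimethylsilyloxy)-1,4-dioxo-1,4,4a,5,8,8a-hexahydro-5,8-ethanonaphthalen-2-yl]-4-methylpent-3-en-1-yl 2-methylpropanoate | CC(C)=CC[C@H](OC(=O)C(C)C)C1=CC(=O)C2C(C1=O)C1(O[Si](C)(C)C)C=CC2(O[Si](C)(C)C)CC1
F3 | step 6 | (1S)-1-[5,8-bis(trimethylsilyloxy)-1,4-dioxo-1,4,5,8-tetrahydro-5,8-ethanonaphthalen-2-yl]-4-methylpent-3-en-1-yl 2-methylpropanoate | CC(C)=CC[C@H](OC(=O)C(C)C)C1=CC(=O)C2=C(C1=O)C1(O[Si](C)(C)C)C=CC2(O[Si](C)(C)C)CC1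
F4 | step 6 | (1S)-1-[5,8-bis(trimethylsilyloxy)-1,4-dioxo-1,4-dihydronaphthalen-2-yl]-4-methylpent-3-en-1-yl 2-methylpropanoate | CC(C)=CC[C@H](OC(=O)C(C)C)C1=CC(=O)c2c(O[Si](C)(C)C)ccc(O[Si](C)(C)C)c2C1=O
F5 | step 4 | (S)-1-(2,5-dimethoxyphenyl)but-3-en-1-yl 2-methylpropanoate | C=CC[C@H](OC(=O)C(C)C)c1cc(OC)ccc1OC
F6 | step 4 | (S)-1-(3,6-dioxocyclohexa-1,4-dien-1-yl)but-3-en-1-yl 2-methylpropanoate | C=CC[C@H](OC(=O)C(C)C)C1=CC(=O)C=CC1=O
F7 | step 1 | 1-(2,5-dimethoxyphenyl)-4-methylpent-3-en-1-one | CC(C)=CCC(=O)c1cc(OC)ccc1OC
F8 | step 2 | (S)-tert-butyl{[1-(2,5-dimethoxyphenyl)but-3-en-1-yl]oxy}dimethylsilane | C=CC[C@H](O[Si](C)(C)C(C)(C)C)c1cc(OC)ccc1OC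
F9 | step 2 | (S)-3-[(tert-butyldimethylsilyl)oxy]-3-(2,5-dimethoxyphenyl)propanal | O=CC[C@H](O[Si](C)(C)C(C)(C)C)c1cc(OC)ccc1OC
F10 | step 2 | (S)-tert-butyl{[1-(2,5-dimethoxyphenyl)-4-methylpent-3-en-1-yl]oxy}dimethylsilane | CC(C)=CC[C@H](O[Si](C)(C)C(C)(C)C)c1cc(OC)ccc1OC
A1 | alternative 1 | 1,4,5,8-tetramethoxynaphthalene-2-carbaldehyde | COc1ccc(OC)c2c(OC)c(C=O)cc(OC)c12
A2 | alternative 1 | (S)-4-methyl-1-(1,4,5,8-tetramethoxynaphthalen-2-yl)pent-3-en-1-yl 2-methylpropanoate | CC(C)=CC[C@H](OC(=O)C(C)C)c1cc(OC)c2c(OC)ccc(OC)c2c1OC
A3 | alternative 1 | (S)-1-(5,8-dimethoxy-1,4-dioxo-1,4-dihydronaphthalen-2-yl)-4-methylpent-3-en-1-yl 2-methylpropanoate | CC(C)=CC[C@H](OC(=O)C(C)C)C1=CC(=O)c2c(OC)ccc(OC)c2C1=O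
A4 | alternative 2 | pentacarbonyl[(2,5-dimethoxyphenyl)(methoxy)methylidene]chromium, (CO)5Cr=C(OMe)Ar | COC(c1cc(OC)ccc1OC)=[Cr](=C=O)(=C=O)(=C=O)(=C=O)=C=O
A5 | alternative 2 | (S)-6-methylhept-5-en-1-yn-3-yl 2-methylpropanoate | CC(C)=CC[C@H](OC(=O)C(C)C)C#C
A6 | alternative 2 | (S)-1-(1-hydroxy-4,5,8-trimethoxynaphthalen-2-yl)-4-methylpent-3-en-1-yl 2-methylpropanoate | CC(C)=CC[C@H](OC(=O)C(C)C)c1cc(OC)c2c(OC)ccc(OC)c2c1O
A7 | alternative 3 | (S)-1-(3,4-dioxocyclobut-1-en-1-yl)-4-methylpent-3-en-1-yl 2-methylpropanoate | CC(C)=CC[C@H](OC(=O)C(C)C)C1=CC(=O)C1=O
A8 | alternative 3 | (1S)-1-[3-(2,5-dimethoxyphenyl)-3-hydroxy-4-oxocyclobut-1-en-1-yl]-4-methylpent-3-en-1-yl 2-methylpropanoate (carbinol centre of the ring left open) | CC(C)=CC[C@H](OC(=O)C(C)C)C1=CC(O)(c2cc(OC)ccc2OC)C1=O
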